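Readings and results were computed with constants of no real substance.

Begin at the early minutes of the south run, where target appears from the first readings while starting material falls steadily.

| setting | south | beta | alpha | gamma | theta |
|---|---|---|---|---|---|
| starting material | 1.5 M | 1.5 M | 1.5 M | 1.5 M | 1.5 M |
| partner | 0.65 equiv | 1.30 equiv | 1.30 equiv | 1.30 equiv | 1.30 equiv |
| temperature | 75 °C |  | 75 °C | 50 °C | 25 °C |
| remark | run made earlier | at 75 °C until 5.0 min, from then on at 25 °C |  |  |  |
| time |  | 15 min | 15 min | 15 min | 15 min |

- south (time / min: target / %, starting material / %): 0.333: 1.1, 98.4; 0.500: 0.1, 98.3; 0.833: 1.4, 96.7; 1.33: 1.5, 95.1; 2.00: 2.9, 93.8; 3.00: 3.7, 89.4; 5.00: 5.5, 82.7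

(each reading ± 0.5 percentage points)

- the earlier runs do not show what temperature does; that part of a forecast is a guess
- a reading or a percentage of target counts all its forms, free or not

* the flask with the highest amount of target, in percent of the starting material charged ("all alike" if they lie within 1.5 percentage points) (beta / alpha / gamma / theta / all alike)
* final target, as a percentage of the starting material charged, in beta
* final target, as a percentage of the starting material charged, in alpha
* final target, as a percentage of the starting material charged, in gamma
* final target, as a percentage of the starting material charged, in theta

Now set two numbers side by side. By 5.00 min the closed south flask has lost 17.3% of its starting material, yet it shows just 5.5% of target. Is the rest waiting in a queue? Test that. A queue in front of target shows as a ratio that climbs with time, but the ratio of target to lost starting material in the south run reads 0.468 at 2.00 min and 0.318 at 5.00 min, so it does not climb.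

So follow one molecule instead. Reckon that in the south run it leaves the starting material, reaches a fork, and ends as target about a third of the time. Call the last reading the target share, the part of the lost starting material that stands as target, which is a selectivity read with the scatter of the readings. Then, while the share holds, reckon target as share times loss.

Commit to a reckoning of my own for alpha: keep the south pace of loss for 15 min, multiply by the share, and get 16.5%. For alpha the forecast gives more; in full it reads 9% in beta, 22% in alpha, 5% in gamma, 0.8% in theta, with alpha on top. In its words: “Alpha should be highest”.

The flasks give 18.5% in beta, 21.8% in alpha, 31.4% in gamma and 15.1% in theta, so gamma holds the most target.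

    partner + tight pair → target (k = 3.57 M⁻¹ min⁻¹, Ea = 50.0 kJ mol⁻¹)
    crystals ⇌ target, rate k2*(cs2 - [target]) while solid is left; crystals form when [target] > cs2 (solubility = 0.0700 M, k = 2.53 min⁻¹)
    tight pair ⇌ loose pair (K = 0.732, k = 203 min⁻¹, Ea = 61.0 kJ mol⁻¹, ΔH = −9.00 kJ mol⁻¹)
    2 starting material → self-condensation product (k = 4.38 × 10⁻⁵ M⁻¹ min⁻¹, Ea = 74.0 kJ mol⁻¹)
    starting material ⇌ tight pair (K = 0.0400, k = 0.0382 min⁻¹, Ea = 89.0 kJ mol⁻¹, ΔH = −90.0 kJ mol⁻¹)
    partner + loose pair → isomer of the product (k = 8.95 M⁻¹ min⁻¹, Ea = 52.0 kJ mol⁻¹)
    (constants at 25 °C)

Apply the share to gamma, which lost 77.1% of its starting material: share times loss gives 24.5% against the 31.4% found. Apply it to the neighbour, a flask like theta kept at 40 °C: the loss there gives 24.9% against 30.5%. In theta at 6.46 min, tight pair turns into loose pair at 35 times the rate at which it gives target, counting the forward rate of that reversible step alone. At the end theta holds 26.3% of isomer of the product against 15.1% of target.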